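## Structural features

The target 27 is a flavone. Benzo ring A is fused through C4a and C8a to the γ-pyrone ring C (O1, C2, C3, C4=O), and aryl ring B is joined to C2 by one C–C bond. Ring A is fully substituted (C5 OH, C6 OMe, C7 OH, C8 OMe, plus the two fusion carbons). C3 carries OMe, and ring B carries OMe at C2' and C4' and OH at C5'. There is no stereocentre, so no stereocentres stand next to each other. The only stereochemical element on the way is an enone double bond whose geometry disappears when ring C closes. The fragile groups are the three free phenols on electron-rich rings, which oxidise easily in base, and the catechol-type intermediates needed to tell O6 from O7. The real difficulty is regiochemical: eight oxygen substituents must be told apart, five methylated and three free, and on ring A they alternate OH/OMe/OH/OMe around a hexasubstituted benzene. The key step uses the fact that O1 and the acyl carbon C4 sit on the neighbouring carbons C8a and C4a, so an aryne across C4a–C8a can take up both. Because C5/C8 and C6/C7 all bear oxygen, that aryne can be made mirror-symmetric (OMe at C5 and C8, OBn at C6 and C7), which removes any orientation problem. The price is a later chelation-controlled demethylation at O5 and an acidity-controlled differentiation of O6 and O7.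

## Logic of the disconnections

27 from 26: the bonds O5–CH3, O7–CH2Ph and O5'–CH(CH3)2 are cut. The three hydroxyls that are free in 27 are placed on the three ethers a chelating Lewis acid removes most easily (peri to C4=O, benzylic, secondary alkyl). One operation then unmasks all of them. The forward step must spare five other aryl or enol methyl ethers.

26 from 25, 24 and 23: the bond O6–CH3 is cut, then O7–CH2Ph, then both benzyl groups are restored on O6 and O7. This is needed because the symmetric ring A building block puts the same group on O6 and O7. Passing through 24 lets the higher acidity of the 7-OH (para to the C4 carbonyl) tell the two apart. The forward steps need a hydrogenolysis that spares the isopropyl ether and the C2=C3 bond, and a regioselective monobenzylation.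

23 from 21 (through 22): the bond O1–C2 is cut and the C2=C3 unsaturation is taken back to the open enone. This removes ring C and leaves an ortho-hydroxyaryl ketone, which is the direct product type of the key step. The forward step is a 6-endo oxa-Michael closure and dehydrogenation that must tolerate benzyl ethers and two electron-rich rings.

21 from 13 and 19 (through 20): the bonds O1–C8a and C4–C4a are cut together. This is the point of highest convergence. Ring A becomes a symmetric pentasubstituted arene, and ring B with C2, C3 and C4 becomes one acid. The forward step requires the aryl anion formed after O-addition to capture the acyl carbon faster than a proton, on a crowded aryne.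

19 from 16 and 17 (through 18), then 16 from 15 and 14: the Cα=Cβ bond (C2–C3 of the flavone) is cut as an aldol condensation. Then the formyl C–C bond and the O–isopropyl bond are cut. Each cut leads to a simple aromatic substitution or alkylation. The forward steps need formylation at the one doubly activated, unhindered position and the Z geometry, which is the stable one.

13 from 10 (through 11 and 12), then 10 from 9: the C–Si and O–S bonds are cut, then the C–Br bond. An ortho-bromophenol is the standard precursor of a 2-silylaryl triflate. The forward steps need an O-to-C silyl shift into a hexasubstituted ring and a clean bromination of an electron-rich phenol.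

9 from 6 (through 7 and 8), then 6 from 5, 5 from 4, 4 from 2 (through 3) and 2 from 1: the cuts are C–OH, C–Br, O–CH3, the C–O bond that replaces the formyl carbon, and the two O–benzyl bonds. The gain is the symmetric tetraether 5, whose two ring hydrogens are equivalent, so neither the bromination nor the later hydroxylation has a regiochemical choice.

## Other disconnections considered

Alternative 1: The cut is O1–C8a. In the forward direction the enol oxygen on the ring B side of the 2-methoxy-1,3-diketone A1 would be coupled with the ortho C–Br bond of ring A under CuI (monovalent copper iodide) catalysis and base. This closes ring C and gives the protected 3-methoxyflavone A2 directly.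
- In its favour: ring C arrives at the flavone oxidation level with the C3 methoxy group in place, so no oxidative step is needed. Ring A of A2 already carries OBn at C5 and C7 and OMe at C6 and C8, so one hydrogenolysis would finish the synthesis. On both points it is better than the chosen plan, which needs step 12 and then steps 13–16.
- Against it here: A1 requires a hexasubstituted ring A in which bromine, the acyl group and four oxygens in the order OBn/OMe/OBn/OMe are all placed without help from symmetry, whereas 13 comes from the symmetric 5. The 2-methoxy-1,3-diketone must be assembled by acyl transfer at a doubly ortho-substituted ketone. The C–Br bond lies between the acyl group and OMe on a very electron-rich ring, where oxidative addition to copper would be slow and protodebromination would compete.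
- Comparison: both key steps belong to well-precedented reaction types. The copper step forms one bond, the aryne step two. What alternative 1 saves at the end it would probably spend in the longer linear build-up of A1, so the two plans are judged about equal in length, with the chosen one simpler in its ring A chemistry.

Alternative 2: The cut is C3–C4. A triazolium-derived carbene would turn the aromatic formyl group of dialdehyde A3 into an acyl anion equivalent (Breslow intermediate) that adds to the aliphatic formyl group. This closes ring C as the 3-hydroxychroman-4-one A4.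
- In its favour: the conditions are metal-free and mild, the C3 oxygen arrives in the ring-forming step, and ring A of A4 is again differentiated as OBn/OMe/OBn/OMe. On this last point it is better than the chosen plan.
- Against it here: A3 contains an α-aryloxy-α-arylacetaldehyde, which would be prone to enolisation and to E1cB loss of the phenoxide under the basic carbene conditions. Either formyl group can become the acyl anion equivalent, and only one sense of the crossed benzoin gives the 4-ketone. The aromatic aldehyde is flanked by two ortho oxygens, which should slow carbene addition. A4 is one oxidation level too low and has a free 3-OH, so dehydrogenation and O-methylation (two steps) would precede deprotection. Two stereocentres are made only to be destroyed.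
- Comparison: it is equal to the chosen plan in needing an oxidation after the key step. It forms one bond where the chosen step forms two. Building A3 (O-alkylation of a hindered salicylaldehyde with an arylacetaldehyde equivalent, then unmasking) would make it longer and less robust.

Alternative 3: The cuts are C4a–C4, C4–C3 and O1–C2, with carbon monoxide as C4. A zerovalent palladium catalyst would insert into the C–I bond of the symmetric iodoresorcinol A5, take up CO and couple the acylpalladium species with the ring B alkyne A6. Amine-mediated 6-endo addition of an ortho hydroxyl to the ynone would then close ring C and give A7.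
- In its favour: three bonds and ring C are formed in one operation from three components, which is the highest convergence of all plans. A5 is symmetric, so either hydroxyl may cyclise and the other becomes the C5–OH. Ring A arrives with OMe at C6 and C8 and one benzyl at O7, so neither the O5 demethylation nor the O6/O7 differentiation of the chosen plan is needed. This is a clear advantage. In its use of ring A symmetry it is the equal of the chosen plan.
- Against it here: A7 has hydrogen at C3. The C3 methoxy group would have to be added after ring closure by C3 oxidation and O-methylation, beside a free 5-OH and two electron-rich rings. That is two or three steps of the least predictable kind. 5-exo closure at the ynone competes with the 6-endo mode. A5 is a very electron-rich, doubly ortho-substituted aryl iodide, open to deiodination and oxidation.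
- Comparison: there would be fewer steps to the flavone nucleus. The disconnection leaves the C3 oxygen unaddressed, whereas the chosen plan brings it in with 19. The total count would probably be similar, with the uncertain chemistry moved to the end.

Key step: step 11

Assumptions and remarks on the chemistry:
- Flavone numbering (O1, C2–C8a, primed positions for ring B) is used for positions of open-chain intermediates as well.
- The double bond of 18, 19 and 21 is taken as Z (OMe and aryl cis, aryl trans to the carbonyl), the more stable geometry. It is erased in step 12.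
- The symmetric OMe/OBn/OBn/OMe pattern of 13 is kept on purpose. An aryne carrying the final OBn/OMe/OBn/OMe pattern would save three late steps, but it has alkoxy groups of equal electronic weight beside both aryne carbons and would add in both orientations.
- Benzyl on ring A and isopropyl on ring B are kept because they are orthogonal in step 13 and fall together in step 16.
- The precursor syntheses are shortened by a one-pot silylation/rearrangement/triflation (step 7) and a telescoped condensation/saponification (step 10).

## Route

Step 1
Reactants: 1 2,3-dihydroxy-4-methoxybenzaldehyde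
Product: 2 2,3-bis(benzyloxy)-4-methoxybenzaldehyde
Conditions: BnBr (2.4 equiv), K2CO3, DMF, 60 °C
Reagents that add atoms: benzyl bromide, BrCc1ccccc1
Why: Williamson etherification of both phenols; the chelated 2-OH needs excess base and gentle heating, and benzyl is chosen because it survives the organolithium steps and is removed later by hydrogenolysis.

Step 2
Reactants: 2 2,3-bis(benzyloxy)-4-methoxybenzaldehyde
Product: 4 2,3-bis(benzyloxy)-4-methoxyphenol, via aryl formate 3 (not isolated)
Conditions: mCPBA, CH2Cl2, 0 °C → rt; then K2CO3 (cat.), MeOH, rt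
Reagents that add atoms: meta-chloroperoxybenzoic acid, OOC(=O)c1cccc(Cl)c1
Why: Dakin-type Baeyer–Villiger oxidation; the ortho and para alkoxy groups make the aryl group migrate in preference to hydride, and the formate is methanolysed in the same pot.

Step 3
Reactants: 4 2,3-bis(benzyloxy)-4-methoxyphenol
Product: 5 2,3-bis(benzyloxy)-1,4-dimethoxybenzene
Conditions: MeI, K2CO3, DMF, rt
Reagents that add atoms: iodomethane, CI
Why: Williamson O-methylation; it gives the symmetric tetraether whose two remaining ring hydrogens are equivalent.

Step 4
Reactants: 5 2,3-bis(benzyloxy)-1,4-dimethoxybenzene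
Product: 6 2,3-bis(benzyloxy)-5-bromo-1,4-dimethoxybenzene
Conditions: NBS (1.0 equiv), MeCN, 0 °C → rt
Reagents that add atoms: N-bromosuccinimide, O=C1CCC(=O)N1Br
Why: Electrophilic aromatic bromination at one of two equivalent positions; the first bromine deactivates the ring against a second, and the polar, radical-free conditions leave the benzylic positions alone.

Step 5
Reactants: 6 2,3-bis(benzyloxy)-5-bromo-1,4-dimethoxybenzene
Product: 9 3,4-bis(benzyloxy)-2,5-dimethoxyphenol, via aryllithium 7 (not isolated), via dimethyl arylboronate 8 (not isolated)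
Conditions: n-BuLi, THF, –78 °C; B(OMe)3, –78 °C → rt; then AcOH, 30% H2O2, 0 °C → rt
Reagents that add atoms: hydrogen peroxide, OO (phenol oxygen); trimethyl borate, COB(OC)OC (boron and methoxy groups of 8 only); n-butyllithium, [Li]CCCC (lithium of 7 only)
Why: Bromine–lithium exchange, borylation and oxidative 1,2-shift of the aryl group from boron to oxygen; exchange at –78 °C is much faster than deprotonation of the benzylic ether positions.

Step 6
Reactants: 9 3,4-bis(benzyloxy)-2,5-dimethoxyphenol
Product: 10 4,5-bis(benzyloxy)-2-bromo-3,6-dimethoxyphenol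
Conditions: NBS (1.0 equiv), CH2Cl2, –40 → 0 °C
Reagents that add atoms: N-bromosuccinimide, O=C1CCC(=O)N1Br
Why: Electrophilic ortho-bromination of a phenol with a single free ring position; low temperature and exact stoichiometry are used to suppress oxidation of the electron-rich ring.

Step 7
Reactants: 10 4,5-bis(benzyloxy)-2-bromo-3,6-dimethoxyphenol
Product: 13 4,5-bis(benzyloxy)-3,6-dimethoxy-2-(trimethylsilyl)phenyl trifluoromethanesulfonate, via aryl trimethylsilyl ether 11 (not isolated), via lithium 2-silylphenolate 12 (not isolated)
Conditions: (Me3Si)2NH, THF, 65 °C, then evaporation; n-BuLi, THF, –100 → –78 °C; Tf2O, –100 °C → rt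
Reagents that add atoms: hexamethyldisilazane, C[Si](C)(C)N[Si](C)(C)C; trifluoromethanesulfonic anhydride, O=S(=O)(OS(=O)(=O)C(F)(F)F)C(F)(F)F; n-butyllithium, [Li]CCCC (lithium of 12 only)
Why: O-silylation, bromine–lithium exchange with 1,3 O-to-C silyl shift (retro-Brook rearrangement) and O-triflation of the phenolate, the standard one-pot entry to 2-silylaryl triflates from 2-bromophenols.

Step 8
Reactants: 14 2,4-dimethoxyphenol
Product: 15 1-isopropoxy-2,4-dimethoxybenzene
Conditions: 2-bromopropane, K2CO3, DMF, 60 °C
Reagents that add atoms: 2-bromopropane, CC(C)Br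
Why: Williamson etherification; the isopropyl ether survives base, fluoride and hydrogenolysis and is cleaved by BCl3 at the end.

Step 9
Reactants: 15 1-isopropoxy-2,4-dimethoxybenzene
Product: 16 5-isopropoxy-2,4-dimethoxybenzaldehyde
Conditions: POCl3, DMF, 0 → 70 °C; then ice-water, NaOAc
Reagents that add atoms: N,N-dimethylformamide, CN(C)C=O (formyl carbon); water, O (carbonyl oxygen)
Why: Vilsmeier–Haack formylation at the position para to one OMe and ortho to the other, the only site activated by two alkoxy groups without lying between them.

Step 10
Reactants: 16 5-isopropoxy-2,4-dimethoxybenzaldehyde; 17 methyl methoxyacetate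
Product: 19 (Z)-3-(5-isopropoxy-2,4-dimethoxyphenyl)-2-methoxyacrylic acid, via methyl ester 18 (not isolated)
Conditions: NaOMe, MeOH/toluene, 0 °C → reflux; then aq NaOH, reflux; then HCl
Reagents that add atoms: sodium hydroxide, [Na+].[OH-] (carboxyl oxygen)
Why: Claisen-type aldol condensation of the ester enolate with the non-enolisable aldehyde and E1cB loss of water, then saponification; the Z acid (aryl trans to carboxyl) is the more stable isomer and should be enriched by the reversible conditions and by crystallisation.

Step 11
Reactants: 13 4,5-bis(benzyloxy)-3,6-dimethoxy-2-(trimethylsilyl)phenyl trifluoromethanesulfonate; 19 (Z)-3-(5-isopropoxy-2,4-dimethoxyphenyl)-2-methoxyacrylic acid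
Product: 21 (Z)-1-[3,4-bis(benzyloxy)-6-hydroxy-2,5-dimethoxyphenyl]-3-(5-isopropoxy-2,4-dimethoxyphenyl)-2-methoxyprop-2-en-1-one, via aryne 20 (not isolated)
Conditions: CsF (4 equiv), 13 (1.5 equiv), THF, 125 °C, sealed tube
Reagents that add atoms: none
Why: Fluoride attacks silicon in 13 and triflate leaves, releasing aryne 20 gradually at high temperature. The caesium carboxylate of 19 adds through oxygen to one aryne carbon, and the ortho aryl anion so formed attacks the ester carbonyl through a four-membered transition state; opening of the strained alkoxide gives the phenolate of 21, so O1–C8a and C4–C4a are both made in one operation. The closest known reaction type is the fluoride-induced insertion of arynes into the C–O bond of carboxylic acids to give ortho-hydroxyaryl ketones, which extends to α,β-unsaturated acids. No ring of the target closes here and no stereocentre is formed; the Z double bond of 19 is not touched. Orientation is no issue because 20 has a mirror plane through the aryne bond (OMe beside each aryne carbon, OBn beyond), so either mode of addition gives 21. The selectivity needed is acyl capture in preference to protonation of the aryl anion; an aprotic medium, excess dried CsF and a low standing concentration of 20 favour it, and the chelated, hindered phenolate of 21 is a poor partner for a second aryne. Any 22 formed from 21 by oxa-Michael addition under these conditions is carried into step 12, where it converges.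

Step 12
Reactants: 21 (Z)-1-[3,4-bis(benzyloxy)-6-hydroxy-2,5-dimethoxyphenyl]-3-(5-isopropoxy-2,4-dimethoxyphenyl)-2-methoxyprop-2-en-1-one
Product: 23 6,7-bis(benzyloxy)-2-(5-isopropoxy-2,4-dimethoxyphenyl)-3,5,8-trimethoxy-4H-chromen-4-one, via 3-methoxyflavanone 22 (not isolated)
Conditions: I2 (10 mol %), DMSO, 120 °C
Reagents that add atoms: none
Why: Iodine-catalysed oxidative cyclisation of a 2'-hydroxychalcone: 6-endo oxa-Michael closure of ring C, α-iodination at C3 and loss of HI, with DMSO reoxidising HI to I2; both stereocentres of 22 are destroyed.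

Step 13
Reactants: 23 6,7-bis(benzyloxy)-2-(5-isopropoxy-2,4-dimethoxyphenyl)-3,5,8-trimethoxy-4H-chromen-4-one
Product: 24 6,7-dihydroxy-2-(5-isopropoxy-2,4-dimethoxyphenyl)-3,5,8-trimethoxy-4H-chromen-4-one
Conditions: H2 (1 atm), 10% Pd/C, EtOAc/MeOH, rt
Reagents that add atoms: none
Why: Catalytic hydrogenolysis of the two benzyl ethers; the tetrasubstituted C2=C3 bond of the vinylogous ester and the isopropyl and methyl ethers are inert, and the air-sensitive diol is used at once.

Step 14
Reactants: 24 6,7-dihydroxy-2-(5-isopropoxy-2,4-dimethoxyphenyl)-3,5,8-trimethoxy-4H-chromen-4-one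
Product: 25 7-(benzyloxy)-6-hydroxy-2-(5-isopropoxy-2,4-dimethoxyphenyl)-3,5,8-trimethoxy-4H-chromen-4-one
Conditions: BnBr (1.05 equiv), K2CO3 (1.1 equiv), degassed DMF, 0 °C → rt, argon
Reagents that add atoms: benzyl bromide, BrCc1ccccc1
Why: Williamson etherification under acidity control: the 7-OH is para to the C4 carbonyl (a vinylogous acid) and much more acidic than the 6-OH, so one equivalent of mild base forms and alkylates only the 7-phenoxide; exclusion of air protects the catechol.

Step 15
Reactants: 25 7-(benzyloxy)-6-hydroxy-2-(5-isopropoxy-2,4-dimethoxyphenyl)-3,5,8-trimethoxy-4H-chromen-4-one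
Product: 26 7-(benzyloxy)-2-(5-isopropoxy-2,4-dimethoxyphenyl)-3,5,6,8-tetramethoxy-4H-chromen-4-one
Conditions: MeI (excess), K2CO3, DMF, 40 °C
Reagents that add atoms: iodomethane, CI
Why: Williamson O-methylation of the only remaining hydroxyl; the hindered 6-OH needs excess reagent and mild heating.

Step 16
Reactants: 26 7-(benzyloxy)-2-(5-isopropoxy-2,4-dimethoxyphenyl)-3,5,6,8-tetramethoxy-4H-chromen-4-one
Product: 27 5,7-dihydroxy-2-(5-hydroxy-2,4-dimethoxyphenyl)-3,6,8-trimethoxy-4H-chromen-4-one
Conditions: BCl3 (6 equiv), C6HMe5, CH2Cl2, –78 → 0 °C; then MeOH, aq NaHCO3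
Reagents that add atoms: none
Why: Lewis-acid ether cleavage: BCl3 bound to C4=O removes the peri 5-O-methyl group through a six-membered chelate and cleaves the benzyl and secondary isopropyl ethers by way of stabilised cations (the benzyl cation is trapped by pentamethylbenzene). The non-chelated methyl ethers at O3, O6, O8, O2' and O4' should survive at or below 0 °C.

## Compound list

1 | 2,3-dihydroxy-4-methoxybenzaldehyde | COc1ccc(C=O)c(O)c1O | starting material
2 | 2,3-bis(benzyloxy)-4-methoxybenzaldehyde | COc1ccc(C=O)c(OCc2ccccc2)c1OCc1ccccc1 | intermediate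
3 | 2,3-bis(benzyloxy)-4-methoxyphenyl formate | COc1ccc(OC=O)c(OCc2ccccc2)c1OCc1ccccc1 | intermediate (not isolated)
4 | 2,3-bis(benzyloxy)-4-methoxyphenol | COc1ccc(O)c(OCc2ccccc2)c1OCc1ccccc1 | intermediate
5 | 2,3-bis(benzyloxy)-1,4-dimethoxybenzene | COc1ccc(OC)c(OCc2ccccc2)c1OCc1ccccc1 | intermediate
6 | 2,3-bis(benzyloxy)-5-bromo-1,4-dimethoxybenzene | COc1cc(Br)c(OC)c(OCc2ccccc2)c1OCc1ccccc1 | intermediate
7 | [3,4-bis(benzyloxy)-2,5-dimethoxyphenyl]lithium | [Li]c1cc(OC)c(OCc2ccccc2)c(OCc2ccccc2)c1OC | intermediate (not isolated)
8 | dimethyl [3,4-bis(benzyloxy)-2,5-dimethoxyphenyl]boronate | COB(OC)c1cc(OC)c(OCc2ccccc2)c(OCc2ccccc2)c1OC | intermediate (not isolated)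
9 | 3,4-bis(benzyloxy)-2,5-dimethoxyphenol | COc1cc(O)c(OC)c(OCc2ccccc2)c1OCc1ccccc1 | intermediate
10 | 4,5-bis(benzyloxy)-2-bromo-3,6-dimethoxyphenol | COc1c(O)c(Br)c(OC)c(OCc2ccccc2)c1OCc1ccccc1 | intermediate
11 | [4,5-bis(benzyloxy)-2-bromo-3,6-dimethoxyphenoxy]trimethylsilane | COc1c(O[Si](C)(C)C)c(Br)c(OC)c(OCc2ccccc2)c1OCc1ccccc1 | intermediate (not isolated)
12 | lithium 4,5-bis(benzyloxy)-3,6-dimethoxy-2-(trimethylsilyl)phenolate | [Li+].[O-]c1c(OC)c(OCc2ccccc2)c(OCc2ccccc2)c(OC)c1[Si](C)(C)C | intermediate (not isolated)
13 | 4,5-bis(benzyloxy)-3,6-dimethoxy-2-(trimethylsilyl)phenyl trifluoromethanesulfonate | COc1c(OCc2ccccc2)c(OCc2ccccc2)c(OC)c(OS(=O)(=O)C(F)(F)F)c1[Si](C)(C)C | intermediate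
14 | 2,4-dimethoxyphenol | COc1ccc(O)c(OC)c1 | starting material
15 | 1-isopropoxy-2,4-dimethoxybenzene | COc1ccc(OC(C)C)c(OC)c1 | intermediate
16 | 5-isopropoxy-2,4-dimethoxybenzaldehyde | COc1cc(OC)c(C=O)cc1OC(C)C | intermediate
17 | methyl methoxyacetate | COCC(=O)OC | starting material
18 | methyl (Z)-3-(5-isopropoxy-2,4-dimethoxyphenyl)-2-methoxyacrylate | CO/C(=C\c1cc(OC(C)C)c(OC)cc1OC)C(=O)OC | intermediate (not isolated)
19 | (Z)-3-(5-isopropoxy-2,4-dimethoxyphenyl)-2-methoxyacrylic acid | CO/C(=C\c1cc(OC(C)C)c(OC)cc1OC)C(=O)O | intermediate
20 | 4,5-bis(benzyloxy)-3,6-dimethoxybenzyne (1,2-didehydrobenzene) | COC1=C(OCc2ccccc2)C(OCc2ccccc2)=C(OC)C#C1 | intermediate (not isolated)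
21 | (Z)-1-[3,4-bis(benzyloxy)-6-hydroxy-2,5-dimethoxyphenyl]-3-(5-isopropoxy-2,4-dimethoxyphenyl)-2-methoxyprop-2-en-1-one | CO/C(=C\c1cc(OC(C)C)c(OC)cc1OC)C(=O)c1c(O)c(OC)c(OCc2ccccc2)c(OCc2ccccc2)c1OC | intermediate
22 | 6,7-bis(benzyloxy)-2-(5-isopropoxy-2,4-dimethoxyphenyl)-3,5,8-trimethoxychroman-4-one (racemic mixture of diastereomers) | COc1cc(OC)c(C2Oc3c(OC)c(OCc4ccccc4)c(OCc4ccccc4)c(OC)c3C(=O)C2OC)cc1OC(C)C | intermediate (not isolated)
23 | 6,7-bis(benzyloxy)-2-(5-isopropoxy-2,4-dimethoxyphenyl)-3,5,8-trimethoxy-4H-chromen-4-one | COc1cc(OC)c(-c2oc3c(OC)c(OCc4ccccc4)c(OCc4ccccc4)c(OC)c3c(=O)c2OC)cc1OC(C)C | intermediate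
24 | 6,7-dihydroxy-2-(5-isopropoxy-2,4-dimethoxyphenyl)-3,5,8-trimethoxy-4H-chromen-4-one | COc1cc(OC)c(-c2oc3c(OC)c(O)c(O)c(OC)c3c(=O)c2OC)cc1OC(C)C | intermediate
25 | 7-(benzyloxy)-6-hydroxy-2-(5-isopropoxy-2,4-dimethoxyphenyl)-3,5,8-trimethoxy-4H-chromen-4-one | COc1cc(OC)c(-c2oc3c(OC)c(OCc4ccccc4)c(O)c(OC)c3c(=O)c2OC)cc1OC(C)C | intermediate
26 | 7-(benzyloxy)-2-(5-isopropoxy-2,4-dimethoxyphenyl)-3,5,6,8-tetramethoxy-4H-chromen-4-one | COc1cc(OC)c(-c2oc3c(OC)c(OCc4ccccc4)c(OC)c(OC)c3c(=O)c2OC)cc1OC(C)C | intermediate
27 | 5,7-dihydroxy-2-(5-hydroxy-2,4-dimethoxyphenyl)-3,6,8-trimethoxy-4H-chromen-4-one | COc1cc(OC)c(-c2oc3c(OC)c(O)c(OC)c(O)c3c(=O)c2OC)cc1O | target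

## Step count and least certain steps

Total step count: 16 (steps 1–7 for 13, steps 8–10 for 19, step 11, steps 12–16). Longest linear sequence: 13 steps (1 → 13 → 21 → 27).

**Step 11 (key step).**
- What may go wrong: the aryl anion formed after O-addition may be protonated before it reaches the carbonyl carbon, which ends the sequence at simple O-arylation. The anion lies between OMe and the ester oxygen and the acyl carbon bears an α-OMe, so acyl transfer is slowed. Fluoride-induced self-reaction of the aryne and a second arylation of the product phenolate are further losses.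
- Fallback (organolithium acylation in place of the aryne): set out from 10 and protect it as the methoxymethyl ether 1,2-bis(benzyloxy)-4-bromo-3,6-dimethoxy-5-(methoxymethoxy)benzene F1 (MOMCl, iPr2NEt, CH2Cl2). Convert 19 into the amide (Z)-3-(5-isopropoxy-2,4-dimethoxyphenyl)-N,2-dimethoxy-N-methylprop-2-enamide F2 (MeNHOMe·HCl, EDC·HCl, iPr2NEt). Bromine–lithium exchange on F1 (n-BuLi, THF, –78 °C) and addition of F2 should give, through the stable tetrahedral chelate, the protected ketone (Z)-1-[3,4-bis(benzyloxy)-2,5-dimethoxy-6-(methoxymethoxy)phenyl]-3-(5-isopropoxy-2,4-dimethoxyphenyl)-2-methoxyprop-2-en-1-one F3. HCl in MeOH at rt removes the acetal, and the route is rejoined at 21.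

**Step 6.**
- What may go wrong: NBS may oxidise the pentaoxygenated phenol towards a quinone, with loss of an alkyl group, in place of ring substitution. The crowded retro-Brook shift of step 7 depends on this material.
- Fallback (directed ortho-metalation in place of bromination and silyl migration): set out from 9 and form the carbamate 3,4-bis(benzyloxy)-2,5-dimethoxyphenyl N-isopropylcarbamate F4 (iPrNCO, Et3N, CH2Cl2). N-Silylation in situ and ortho-lithiation between the carbamate and OMe (TBSOTf, TMEDA; n-BuLi, TMEDA, Et2O, –78 °C; TMSCl) should give 4,5-bis(benzyloxy)-3,6-dimethoxy-2-(trimethylsilyl)phenyl N-isopropylcarbamate F5. Carbamate cleavage and triflation in one pot (Et2NH, DBU, MeCN, 40 °C; then PhNTf2) returns to the route at 13, bypassing steps 6 and 7.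

**Step 10.**
- What may go wrong: addition of the ester enolate to the electron-rich, ortho-substituted aldehyde may be slow, so self-condensation of 17 and base-induced loss of the aldehyde take over.
- Fallback (phosphonate olefination in place of aldol condensation): set out from 16 and carry out a Horner–Wadsworth–Emmons reaction with commercial methyl 2-(dimethoxyphosphoryl)-2-methoxyacetate (NaH, THF, 0 °C → rt) to give 18, which is isolated. The Z isomer is enriched by crystallisation or iodine-catalysed equilibration. LiOH in THF/H2O then returns to the route at 19. Further compounds: none F0.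

**Step 12.**
- What may go wrong: HI formed at 120 °C may cleave benzyl or peri-methyl ethers, iodine may substitute the electron-rich ring B, or dehydrogenation may stall at the methoxy-bearing C3.
- Fallback (separate ring closure and metal-catalysed dehydrogenation): set out from 21, close ring C under mild base (NaOAc, EtOH, reflux) and isolate 22. Dehydrogenate it with Pd(OCOCF3)2 (cat.), DMSO, O2 (1 atm), 80 °C, through the palladium enolate and β-hydride elimination, to return at 23. Further compounds: none F0.

**Step 14.**
- What may go wrong: regiocontrol may erode (alkylation at O6 or at both oxygens), and the electron-rich catechol may be degraded oxidatively once it is deprotonated.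
- Fallback (selectivity from ester lability, catechol never free in base): set out from 24 and acetylate it (Ac2O, pyridine) to 2-(5-isopropoxy-2,4-dimethoxyphenyl)-3,5,8-trimethoxy-4-oxo-4H-chromene-6,7-diyl diacetate F6. Heating with BnBr, K2CO3 and KI in acetone should exchange only the 7-acetate, the ester of the most acidic phenol, for benzyl. This gives 7-(benzyloxy)-2-(5-isopropoxy-2,4-dimethoxyphenyl)-3,5,8-trimethoxy-4-oxo-4H-chromen-6-yl acetate F7. K2CO3 in MeOH removes the 6-acetate and returns to the route at 25.

**Step 16.**
- What may go wrong: methyl ethers at O3 or O6 next to the boron-chelated centres may be lost, or the isopropyl group may be removed incompletely when all three cleavages are forced in one pot.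
- Fallback (reductive and Lewis-acid cleavages separated): set out from 26 and remove the benzyl group by hydrogenolysis (H2, 10% Pd/C, EtOAc/MeOH) to 7-hydroxy-2-(5-isopropoxy-2,4-dimethoxyphenyl)-3,5,6,8-tetramethoxy-4H-chromen-4-one F8. Treat F8 with only enough BCl3 (3 equiv, CH2Cl2, –78 → 0 °C) for the chelated 5-OMe and the isopropyl ether, with no benzyl cation to scavenge. This arrives at 27.

## Further compounds

F1 | step 11 | 1,2-bis(benzyloxy)-4-bromo-3,6-dimethoxy-5-(methoxymethoxy)benzene | COCOc1c(OC)c(OCc2ccccc2)c(OCc2ccccc2)c(OC)c1Br
F2 | step 11 | (Z)-3-(5-isopropoxy-2,4-dimethoxyphenyl)-N,2-dimethoxy-N-methylprop-2-enamide | CO/C(=C\c1cc(OC(C)C)c(OC)cc1OC)C(=O)N(C)OC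
F3 | step 11 | (Z)-1-[3,4-bis(benzyloxy)-2,5-dimethoxy-6-(methoxymethoxy)phenyl]-3-(5-isopropoxy-2,4-dimethoxyphenyl)-2-methoxyprop-2-en-1-one | CO/C(=C\c1cc(OC(C)C)c(OC)cc1OC)C(=O)c1c(OCOC)c(OC)c(OCc2ccccc2)c(OCc2ccccc2)c1OC
F4 | step 6 | 3,4-bis(benzyloxy)-2,5-dimethoxyphenyl N-isopropylcarbamate | COc1cc(OC(=O)NC(C)C)c(OC)c(OCc2ccccc2)c1OCc1ccccc1
F5 | step 6 | 4,5-bis(benzyloxy)-3,6-dimethoxy-2-(trimethylsilyl)phenyl N-isopropylcarbamate | COc1c(OCc2ccccc2)c(OCc2ccccc2)c(OC)c(OC(=O)NC(C)C)c1[Si](C)(C)C
F0 | step 10 | none | none
F0 | step 12 | none | none
F6 | step 14 | 2-(5-isopropoxy-2,4-dimethoxyphenyl)-3,5,8-trimethoxy-4-oxo-4H-chromene-6,7-diyl diacetate | COc1cc(OC)c(-c2oc3c(OC)c(OC(C)=O)c(OC(C)=O)c(OC)c3c(=O)c2OC)cc1OC(C)C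
F7 | step 14 | 7-(benzyloxy)-2-(5-isopropoxy-2,4-dimethoxyphenyl)-3,5,8-trimethoxy-4-oxo-4H-chromen-6-yl acetate | COc1cc(OC)c(-c2oc3c(OC)c(OCc4ccccc4)c(OC(C)=O)c(OC)c3c(=O)c2OC)cc1OC(C)C
F8 | step 16 | 7-hydroxy-2-(5-isopropoxy-2,4-dimethoxyphenyl)-3,5,6,8-tetramethoxy-4H-chromen-4-one | COc1cc(OC)c(-c2oc3c(OC)c(O)c(OC)c(OC)c3c(=O)c2OC)cc1OC(C)C
A1 | alternative 1 | 1-[2,4-bis(benzyloxy)-6-bromo-3,5-dimethoxyphenyl]-3-[5-(benzyloxy)-2,4-dimethoxyphenyl]-2-methoxypropane-1,3-dione | COc1cc(OC)c(C(=O)C(OC)C(=O)c2c(Br)c(OC)c(OCc3ccccc3)c(OC)c2OCc2ccccc2)cc1OCc1ccccc1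
A2 | alternative 1 | 5,7-bis(benzyloxy)-2-[5-(benzyloxy)-2,4-dimethoxyphenyl]-3,6,8-trimethoxy-4H-chromen-4-one | COc1cc(OC)c(-c2oc3c(OC)c(OCc4ccccc4)c(OC)c(OCc4ccccc4)c3c(=O)c2OC)cc1OCc1ccccc1
A3 | alternative 2 | 2,4-bis(benzyloxy)-6-{1-[5-(benzyloxy)-2,4-dimethoxyphenyl]-2-oxoethoxy}-3,5-dimethoxybenzaldehyde (racemic) | COc1cc(OC)c(C(C=O)Oc2c(OC)c(OCc3ccccc3)c(OC)c(OCc3ccccc3)c2C=O)cc1OCc1ccccc1
A4 | alternative 2 | 5,7-bis(benzyloxy)-2-[5-(benzyloxy)-2,4-dimethoxyphenyl]-3-hydroxy-6,8-dimethoxychroman-4-one (mixture of diastereomers) | COc1cc(OC)c(C2Oc3c(OC)c(OCc4ccccc4)c(OC)c(OCc4ccccc4)c3C(=O)C2O)cc1OCc1ccccc1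
A5 | alternative 3 | 5-(benzyloxy)-2-iodo-4,6-dimethoxybenzene-1,3-diol | COc1c(O)c(I)c(O)c(OC)c1OCc1ccccc1
A6 | alternative 3 | 1-(benzyloxy)-5-ethynyl-2,4-dimethoxybenzene | COc1cc(OC)c(C#C)cc1OCc1ccccc1
A7 | alternative 3 | 7-(benzyloxy)-2-[5-(benzyloxy)-2,4-dimethoxyphenyl]-5-hydroxy-6,8-dimethoxy-4H-chromen-4-one | COc1cc(OC)c(-c2cc(=O)c3c(O)c(OC)c(OCc4ccccc4)c(OC)c3o2)cc1OCc1ccccc1
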